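**Strategy.** Everything rests on closing ring A last, by the C4a–C5 bond, onto a finished chiral C ring. The (2S)-2-aryl-2,3-dihydropyran-4-one already holds C2, O1 and C4, and its vinylogous-ester α-carbon is the future C4a. A 6-CH2–CO–CH(geranyl)–CO2tBu chain supplies C8, C7, C6 and C5. Heating unmasks the β-keto ester as an acylketene that acylates C4a, closes the carbocycle and aromatises to the 5,7-dihydroxy-6-geranyl ring in one operation. The geranyl position therefore follows from connectivity, and the C2–O1 bond is never exposed to strong base. The precursor is the tert-butyl ester, chosen so that the electrophile forms without enolate chemistry.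

Key step: step 8

Remark on the chemistry: the ester alkyl group of the cyclisation precursor is a leaving group and is taken as tert-butyl instead of methyl. The (S,S)-TsDPEN–Ru catalyst is assumed to reduce the aryl ketone with the facial sense it shows for aryl alkyl ketones, and the antipodal catalyst would be used otherwise.

Step 1
Reactants: 1 ethyl 3-(3,4-dimethoxyphenyl)-3-oxopropanoate
Product: 2 ethyl (3S)-3-(3,4-dimethoxyphenyl)-3-hydroxypropanoate
Conditions: RuCl(p-cymene)[(S,S)-TsDPEN] (1 mol %), HCO2H–Et3N (5:2), 30 °C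
Reagents that add atoms: none
Why: Noyori–Ikariya asymmetric transfer hydrogenation of an aryl ketone, in which the Ru–H/N–H pair delivers hydride to the Re face through the CH/π-organised six-membered transition state and so sets the (S)-carbinol that becomes C2 of the flavanone.

Step 2
Reactants: 2 ethyl (3S)-3-(3,4-dimethoxyphenyl)-3-hydroxypropanoate
Product: 3 (3S)-3-(3,4-dimethoxyphenyl)-3-hydroxy-N-methoxy-N-methylpropanamide
Conditions: MeNH(OMe)·HCl, i-PrMgCl, THF, −20 to 0 °C; aq. NH4Cl
Reagents that add atoms: N,O-dimethylhydroxylamine hydrochloride, CNOC.Cl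
Why: Weinreb amide formation by magnesium-amide aminolysis of the ester, with the hydroxyl carried as its magnesium alkoxide and the carbinol stereocentre untouched.

Step 3
Reactants: 3 (3S)-3-(3,4-dimethoxyphenyl)-3-hydroxy-N-methoxy-N-methylpropanamide; 4 allyl acetoacetate
Product: 7 allyl 2-[(2S)-2-(3,4-dimethoxyphenyl)-4-oxo-3,4-dihydro-2H-pyran-6-yl]acetate, via acetoacetate dianion 5 (not isolated), via hydroxy diketo ester 6 (not isolated)
Conditions: 4 (3.3 equiv), LDA (6.6 equiv), THF, −78 to −40 °C; 3, −78 to −20 °C; AcOH; crude, PPTS (cat.), 4 Å MS, CH2Cl2, rt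
Reagents that add atoms: none
Why: Claisen-type acylation of the Weiler dianion at its γ-carbon by the Weinreb amide gives the 7-hydroxy-3,5-diketo ester, whose hydroxyl can reach only the C3 ketone through a six-membered hemiketal, so mild acid dehydrates it to the dihydropyranone without breaking the C–O bond of the stereocentre.

Step 4
Reactants: 7 allyl 2-[(2S)-2-(3,4-dimethoxyphenyl)-4-oxo-3,4-dihydro-2H-pyran-6-yl]acetate
Product: 8 2-[(2S)-2-(3,4-dimethoxyphenyl)-4-oxo-3,4-dihydro-2H-pyran-6-yl]acetic acid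
Conditions: Pd(PPh3)4 (3 mol %), sodium 2-ethylhexanoate, EtOAc/CH2Cl2, rt; cold 0.5 M HCl to pH 3
Reagents that add atoms: none
Why: Tsuji–Trost deallylation transfers the allyl group to a carboxylate acceptor under near-neutral conditions, which spares the acid- and base-sensitive benzylic C2–O1 bond.

Step 5
Reactants: 9 tert-butyl methyl malonate; 10 geranyl bromide
Product: 12 1-tert-butyl 3-methyl 2-[(2E)-3,7-dimethylocta-2,6-dienyl]malonate (racemic), via sodium enolate 11 (not isolated)
Conditions: 9 (1.5 equiv), NaH, THF, 0 °C; 10, 0 °C to rt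
Reagents that add atoms: none
Why: Malonic ester alkylation by SN2 at the primary allylic bromide keeps the E geometry of the geranyl unit, and the excess of malonate suppresses dialkylation.

Step 6
Reactants: 12 1-tert-butyl 3-methyl 2-[(2E)-3,7-dimethylocta-2,6-dienyl]malonate
Product: 13 3-tert-butoxy-2-[(2E)-3,7-dimethylocta-2,6-dienyl]-3-oxopropanoic acid (racemic)
Conditions: LiOH·H2O (1.05 equiv), THF/MeOH/H2O, 0 °C; cold 1 M HCl to pH 3
Reagents that add atoms: lithium hydroxide monohydrate, [Li+].[OH-].O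
Why: Saponification attacks the unhindered methyl ester and not the tert-butyl ester, and stops at the mono-carboxylate.

Step 7
Reactants: 8 2-[(2S)-2-(3,4-dimethoxyphenyl)-4-oxo-3,4-dihydro-2H-pyran-6-yl]acetic acid; 13 3-tert-butoxy-2-[(2E)-3,7-dimethylocta-2,6-dienyl]-3-oxopropanoic acid
Product: 16 tert-butyl 2-[(2E)-3,7-dimethylocta-2,6-dienyl]-4-[(2S)-2-(3,4-dimethoxyphenyl)-4-oxo-3,4-dihydro-2H-pyran-6-yl]-3-oxobutanoate (either epimer at the malonyl carbon), via acyl imidazolide 14 (not isolated), via magnesium half-malonate 15 (not isolated)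
Conditions: 8, CDI, THF, 0 °C to rt; 13 (2.2 equiv), Mg(OEt)2, THF, rt, concentrated; combined in THF, rt to 40 °C; cold 0.5 M HCl
Reagents that add atoms: none
Why: Masamune–Brooks decarboxylative Claisen condensation, in which the magnesium enolate of the half-malonate is C-acylated by the acyl imidazolide and loses CO2, so the α-geranyl β-keto ester forms without any base strong enough to deprotonate C3 of the pyranone.

Step 8
Reactants: 16 tert-butyl 2-[(2E)-3,7-dimethylocta-2,6-dienyl]-4-[(2S)-2-(3,4-dimethoxyphenyl)-4-oxo-3,4-dihydro-2H-pyran-6-yl]-3-oxobutanoate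
Product: 19 (2S)-2-(3,4-dimethoxyphenyl)-6-[(2E)-3,7-dimethylocta-2,6-dienyl]-5,7-dihydroxy-2,3-dihydro-4H-chromen-4-one (CNP0268555.1), via acylketene 17 (not isolated), via dienone tautomer 18 (not isolated)
Conditions: xylenes (2 mM), 135 °C, slow N2 sweep; silica gel chromatography
Reagents that add atoms: none
Why: Proposed new method: on heating, the enol of the tert-butyl β-keto ester expels tert-butanol through a six-membered transition state to give the α-geranyl acylketene 17, whose ketene carbon is attacked by C5 of the pyranone (the α-carbon of the vinylogous ester O1–C6=C5–C4=O), forming the C4a–C5 bond and the dienone 18, which enolises irreversibly to the phloroglucinol ring. The closest known reaction types are the Claisen cyclisation of 3,5,7-triketo esters to acylphloroglucinols, the capture of thermally generated acylketenes by enol-type carbon nucleophiles, and the 6π-electrocyclisation of dienylketenes to phenols, the enol tautomer of 17 being such a (Z)-dienylketene. Ring A closes as a six-membered ring in a 6-(enolendo)-exo-dig C-acylation, or equivalently by disrotatory 6π closure of that enol tautomer. No lasting stereocentre is formed, since C4a becomes aromatic, and C2 is not touched because no base, acid or nucleophile is present to open the C2–O1 bond. The step needs C- over O-acylation and intra- over intermolecular capture: O-attack would require a four- or eight-membered ring, the geranyl group sits on the ketene carbon so 6- versus 8-substitution is fixed by connectivity, and high dilution suppresses ketene dimerisation.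

**Compound list**

1 | ethyl 3-(3,4-dimethoxyphenyl)-3-oxopropanoate | CCOC(=O)CC(=O)c1ccc(OC)c(OC)c1 | starting material
2 | ethyl (3S)-3-(3,4-dimethoxyphenyl)-3-hydroxypropanoate | CCOC(=O)C[C@H](O)c1ccc(OC)c(OC)c1 | intermediate
3 | (3S)-3-(3,4-dimethoxyphenyl)-3-hydroxy-N-methoxy-N-methylpropanamide | CON(C)C(=O)C[C@H](O)c1ccc(OC)c(OC)c1 | intermediate
4 | allyl acetoacetate (prop-2-enyl 3-oxobutanoate) | CC(=O)CC(=O)OCC=C | starting material
5 | dilithium dianion of allyl acetoacetate | [Li+].[Li+].C=C([O-])C=C([O-])OCC=C | intermediate (not isolated)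
6 | allyl (7S)-7-(3,4-dimethoxyphenyl)-7-hydroxy-3,5-dioxoheptanoate | C=CCOC(=O)CC(=O)CC(=O)C[C@H](O)c1ccc(OC)c(OC)c1 | intermediate (not isolated)
7 | allyl 2-[(2S)-2-(3,4-dimethoxyphenyl)-4-oxo-3,4-dihydro-2H-pyran-6-yl]acetate | C=CCOC(=O)CC1=CC(=O)C[C@@H](c2ccc(OC)c(OC)c2)O1 | intermediate
8 | 2-[(2S)-2-(3,4-dimethoxyphenyl)-4-oxo-3,4-dihydro-2H-pyran-6-yl]acetic acid | OC(=O)CC1=CC(=O)C[C@@H](c2ccc(OC)c(OC)c2)O1 | intermediate
9 | tert-butyl methyl malonate | COC(=O)CC(=O)OC(C)(C)C | starting material
10 | geranyl bromide ((2E)-1-bromo-3,7-dimethylocta-2,6-diene) | CC(C)=CCC/C(C)=C/CBr | starting material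
11 | sodium enolate of tert-butyl methyl malonate | [Na+].COC(=O)[CH-]C(=O)OC(C)(C)C | intermediate (not isolated)
12 | 1-tert-butyl 3-methyl 2-[(2E)-3,7-dimethylocta-2,6-dienyl]malonate (racemic) | COC(=O)C(C/C=C(\C)CCC=C(C)C)C(=O)OC(C)(C)C | intermediate
13 | 3-tert-butoxy-2-[(2E)-3,7-dimethylocta-2,6-dienyl]-3-oxopropanoic acid (racemic) | OC(=O)C(C/C=C(\C)CCC=C(C)C)C(=O)OC(C)(C)C | intermediate
14 | 1-{2-[(2S)-2-(3,4-dimethoxyphenyl)-4-oxo-3,4-dihydro-2H-pyran-6-yl]acetyl}imidazole | O=C(CC1=CC(=O)C[C@@H](c2ccc(OC)c(OC)c2)O1)n1ccnc1 | intermediate (not isolated)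
15 | magnesium bis[3-tert-butoxy-2-geranyl-3-oxopropanoate] | [Mg+2].[O-]C(=O)C(C/C=C(\C)CCC=C(C)C)C(=O)OC(C)(C)C.[O-]C(=O)C(C/C=C(\C)CCC=C(C)C)C(=O)OC(C)(C)C | intermediate (not isolated)
16 | tert-butyl 2-[(2E)-3,7-dimethylocta-2,6-dienyl]-4-[(2S)-2-(3,4-dimethoxyphenyl)-4-oxo-3,4-dihydro-2H-pyran-6-yl]-3-oxobutanoate (epimers at the malonyl carbon) | CC(C)(C)OC(=O)C(C/C=C(\C)CCC=C(C)C)C(=O)CC1=CC(=O)C[C@@H](c2ccc(OC)c(OC)c2)O1 | intermediate (key-step precursor)
17 | 2-geranyl-4-[(2S)-2-(3,4-dimethoxyphenyl)-4-oxo-3,4-dihydro-2H-pyran-6-yl]but-1-ene-1,3-dione (acylketene) | O=C=C(C/C=C(\C)CCC=C(C)C)C(=O)CC1=CC(=O)C[C@@H](c2ccc(OC)c(OC)c2)O1 | intermediate (not isolated)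
18 | (2S)-2-(3,4-dimethoxyphenyl)-6-geranyl-7-hydroxy-2,3-dihydro-4aH-chromene-4,5-dione (keto tautomer of 19, C4a unspecified) | COc1ccc([C@@H]2CC(=O)C3C(=O)C(C/C=C(\C)CCC=C(C)C)=C(O)C=C3O2)cc1OC | intermediate (not isolated)
19 | (2S)-2-(3,4-dimethoxyphenyl)-6-[(2E)-3,7-dimethylocta-2,6-dienyl]-5,7-dihydroxy-2,3-dihydro-4H-chromen-4-one (CNP0268555.1) | COc1ccc([C@@H]2CC(=O)c3c(cc(O)c(C/C=C(\C)CCC=C(C)C)c3O)O2)cc1OC | target

**Step count.** Total: 8 steps. Longest linear sequence: 6 steps (1, 2, 3, 4, 7, 8).

**Steps most likely to fail**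

1. Step 8 (Proposed new method). The acylketene may form but be consumed by intermolecular dimerisation or by capture of adventitious water, or the neutral pyranone α-carbon may be too weak a nucleophile, so that ring A does not close. The fallback uses known chemistry, brings ring A in as an arene, sets out from geranyl bromide 10 and returns at 19.
   - The known 3,5-bis(methoxymethoxy)phenol is silylated (TIPSCl, imidazole) to [3,5-bis(methoxymethoxy)phenoxy]triisopropylsilane F1.
   - Lithiation between the two MOM ethers (n-BuLi, THF, 0 °C) and allylation with 10 (CuI cat.) give [4-geranyl-3,5-bis(methoxymethoxy)phenoxy]triisopropylsilane F2.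
   - A second ortho-lithiation at −78 °C and acylation with N-methoxy-N-methyl-3-(trimethylsilyl)propiolamide give 1-[3-geranyl-2,4-bis(methoxymethoxy)-6-(triisopropylsilyloxy)phenyl]-3-(trimethylsilyl)prop-2-yn-1-one F3.
   - TBAF removes both silyl groups and the phenoxide adds 6-endo-dig to the ynone to give 6-geranyl-5,7-bis(methoxymethoxy)-4H-chromen-4-one F4. Its substitution pattern is fixed by the symmetry of F2.
   - Rhodium-catalysed asymmetric 1,4-addition of 3,4-dimethoxyphenylboronic acid (Hayashi–Miyaura conditions, chiral bisphosphine of the antipode that delivers 2S) gives (2S)-2-(3,4-dimethoxyphenyl)-6-geranyl-5,7-bis(methoxymethoxy)-2,3-dihydro-4H-chromen-4-one F5.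
   - ZnBr2/n-PrSH in CH2Cl2 removes the MOM groups to give 19.

2. Step 7. C-acylation of the hindered α-geranyl magnesium malonate may be slow, so the enolisable acyl imidazolide is lost to self-condensation through its ketene or dienolate. The fallback introduces the geranyl group after the β-keto ester is made, sets out from acid 8 and returns at 16. Acid 8 is activated with CDI and condensed with the magnesium salt of unsubstituted mono-tert-butyl malonate, which is acylated far more readily, to give tert-butyl 4-[(2S)-2-(3,4-dimethoxyphenyl)-4-oxo-3,4-dihydro-2H-pyran-6-yl]-3-oxobutanoate F6. This is C-alkylated at the carbon between ketone and ester, expected to be its most acidic position, with geranyl bromide 10 (K2CO3, acetone, rt) to give 16.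

3. Step 3. The lithium alkoxide of 3 may suffer α-deprotonation or retro-aldol cleavage in the strongly basic dianion medium, lowering conversion, or the free electron-rich benzylic carbinol may ionise during the acid-promoted dehydration. The fallback masks the hydroxyl and releases it only at ring closure, sets out from 3 and returns at 7. Compound 3 is silylated (TBSCl, imidazole, DMF) to (3S)-3-(tert-butyldimethylsilyloxy)-3-(3,4-dimethoxyphenyl)-N-methoxy-N-methylpropanamide F7. Acylation of dianion 5 with F7 gives allyl (7S)-7-(tert-butyldimethylsilyloxy)-7-(3,4-dimethoxyphenyl)-3,5-dioxoheptanoate F8. HF·pyridine in THF/pyridine removes the silyl group, and the released hydroxyl cyclodehydrates onto the C3 ketone to give 7.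

**Further compounds**

F1 | step 8 | [3,5-bis(methoxymethoxy)phenoxy]triisopropylsilane | COCOc1cc(OCOC)cc(O[Si](C(C)C)(C(C)C)C(C)C)c1
F2 | step 8 | [4-geranyl-3,5-bis(methoxymethoxy)phenoxy]triisopropylsilane | COCOc1cc(O[Si](C(C)C)(C(C)C)C(C)C)cc(OCOC)c1C/C=C(\C)CCC=C(C)C
F3 | step 8 | 1-[3-geranyl-2,4-bis(methoxymethoxy)-6-(triisopropylsilyloxy)phenyl]-3-(trimethylsilyl)prop-2-yn-1-one | COCOc1c(C/C=C(\C)CCC=C(C)C)c(OCOC)cc(O[Si](C(C)C)(C(C)C)C(C)C)c1C(=O)C#C[Si](C)(C)C
F4 | step 8 | 6-geranyl-5,7-bis(methoxymethoxy)-4H-chromen-4-one | O=c1ccoc2cc(OCOC)c(C/C=C(\C)CCC=C(C)C)c(OCOC)c12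
F5 | step 8 | (2S)-2-(3,4-dimethoxyphenyl)-6-geranyl-5,7-bis(methoxymethoxy)-2,3-dihydro-4H-chromen-4-one | COc1ccc([C@@H]2CC(=O)c3c(cc(OCOC)c(C/C=C(\C)CCC=C(C)C)c3OCOC)O2)cc1OC
F6 | step 7 | tert-butyl 4-[(2S)-2-(3,4-dimethoxyphenyl)-4-oxo-3,4-dihydro-2H-pyran-6-yl]-3-oxobutanoate | CC(C)(C)OC(=O)CC(=O)CC1=CC(=O)C[C@@H](c2ccc(OC)c(OC)c2)O1
F7 | step 3 | (3S)-3-(tert-butyldimethylsilyloxy)-3-(3,4-dimethoxyphenyl)-N-methoxy-N-methylpropanamide | CON(C)C(=O)C[C@H](O[Si](C)(C)C(C)(C)C)c1ccc(OC)c(OC)c1
F8 | step 3 | allyl (7S)-7-(tert-butyldimethylsilyloxy)-7-(3,4-dimethoxyphenyl)-3,5-dioxoheptanoate | C=CCOC(=O)CC(=O)CC(=O)C[C@H](O[Si](C)(C)C(C)(C)C)c1ccc(OC)c(OC)c1
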